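**Retrosynthetic overview** (disconnections listed from the deepest to the last bond made)
- Four-membered carbocycle, formed first: [2+2] of methyl eugenol 1 with dichloroketene 3 (from trichloroacetyl chloride 2) gives 4, which is dechlorinated to the prochiral cyclobutanone 5.
- Key disconnection, lactone O1–C5 bond: (R)-lactone 7 comes from 5 by enantioselective oxygen insertion (Baeyer–Villiger desymmetrization through Criegee adduct 6). The carbocycle is expanded to the lactone ring (second and last ring event) and the only stereocentre is set here.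
- Exocyclic (E)-C=C, made last: 7 plus vanillin acetate 8 in a one-pot aldol addition, acetylation, E1cB elimination and de-acetylation (through 9, 10, 11, 12) gives target 13. Both arenes are bought intact.

Assumption: the sense of induction of the new catalyst in step 3 cannot be predicted with certainty. The route is written for the catalyst enantiomer that gives 7 (checked by chiral HPLC and optical rotation).

Step 1
Reactants: 1 methyl eugenol (4-allyl-1,2-dimethoxybenzene), 2 trichloroacetyl chloride
Product: 4 racemic 2,2-dichloro-3-(3,4-dimethoxybenzyl)cyclobutan-1-one, via dichloroketene 3 (not isolated)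
Conditions: Zn(Cu) couple (2.5 equiv), Et2O–DME 5:1, 2 added over 2 h at 20 °C, then reflux 2 h
Reagents that add atoms: none
Why: Zinc dechlorinates 2 to dichloroketene 3, whose thermal ketene–alkene [2+2] cycloaddition with the terminal alkene of 1 is regioselective (carbonyl carbon to the CH2 terminus), while DME ties up ZnCl2 so the veratrole ring is not acylated; the new stereocentre is formed racemic and loses its stereogenic character in step 2.

Step 2
Reactants: 4 racemic 2,2-dichloro-3-(3,4-dimethoxybenzyl)cyclobutan-1-one
Product: 5 prochiral ketone 3-(3,4-dimethoxybenzyl)cyclobutan-1-one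
Conditions: Zn dust (6 equiv), AcOH, 20 → 50 °C, 3 h
Reagents that add atoms: none
Why: Reductive dehalogenation of the α,α-dichloroketone by zinc in acetic acid (through zinc enolates) removes both chlorines and leaves the ketone, the arene and the methyl ethers untouched, giving an achiral ketone with two enantiotopic α-CH2 groups.

Step 3
Reactants: 5 prochiral ketone 3-(3,4-dimethoxybenzyl)cyclobutan-1-one
Product: 7 (R)-4-(3,4-dimethoxybenzyl)dihydrofuran-2(3H)-one, via Criegee adduct 6 (not isolated)
Conditions: C2-symmetric imidodiphosphoric acid HN[P(=O)(O2R*)]2, R*(OH)2 = 3,3'-bis(2,4,6-triethylphenyl)-1,1'-bi-2-naphthol (5 mol %; catalyst enantiomer selected for the R lactone), 35% aq. H2O2 (1.5 equiv), CHCl3, −40 °C, 36 h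
Reagents that add atoms: hydrogen peroxide, OO
Why: Proposed new method: a confined chiral imidodiphosphoric acid as catalyst for the Baeyer–Villiger desymmetrization of a prochiral cyclobutanone with H2O2, not yet described as far as is known; its P=O/P–OH pair adds H2O2 to the strained ketone and then holds Criegee adduct 6 by two hydrogen bonds inside the narrow cleft walled by the four 2,4,6-triethylphenyl groups, so the flexible veratrylmethyl arm can leave only through the one open channel, which fixes the O–O bond antiperiplanar to just one of the two enantiotopic ring CH2 groups, and that CH2 migrates to oxygen with loss of water, forming the O1–C5 bond and setting C4 as R in the same event; the closest known reaction types are the BINOL-phosphoric-acid-catalysed H2O2 Baeyer–Villiger oxidation of 3-substituted cyclobutanones (only moderately selective for CH2-spaced 3-benzyl substrates, where an open catalyst cannot grip the remote arm) and the imidodiphosphoric-acid-catalysed sulfoxidation with H2O2.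

Step 4
Reactants: 7 (R)-4-(3,4-dimethoxybenzyl)dihydrofuran-2(3H)-one, 8 vanillin acetate (4-formyl-2-methoxyphenyl acetate)
Product: 13 (3E,4R)-4-(3,4-dimethoxybenzyl)-3-(4-hydroxy-3-methoxybenzylidene)oxolan-2-one (the target), via lithium enolate 9 (not isolated), via lithium aldolate 10 (not isolated), via aldol acetate 11 (not isolated), via O-acetyl target 12 (not isolated)
Conditions: LiN(SiMe3)2 (1.1 equiv), THF, −78 °C; 8 (1.1 equiv), −78 °C, 30 min; Ac2O (2.5 equiv), −78 → 0 °C; DBU (3 equiv), 20 → 50 °C, 2 h; pyrrolidine (5 equiv), 0 °C, 30 min; 1 M HCl work-up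
Reagents that add atoms: none
Why: Directed aldol addition of enolate 9 to the aldehyde of 8 at −78 °C (much faster than attack on the aryl acetate), O-acetylation of aldolate 10 and DBU-promoted E1cB elimination of acetate from 11 give the thermodynamically preferred E-arylidene lactone 12 (aryl anti to the lactone C=O), whose aryl acetate is then cleaved selectively by aminolysis with pyrrolidine; C4 is never enolisable in this sequence and keeps its R configuration.

**Compound list**
1 | methyl eugenol (4-allyl-1,2-dimethoxybenzene) | C=CCc1ccc(OC)c(OC)c1 | starting material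
2 | trichloroacetyl chloride | ClC(=O)C(Cl)(Cl)Cl | starting material
3 | dichloroketene | ClC(Cl)=C=O | intermediate (not isolated)
4 | racemic 2,2-dichloro-3-(3,4-dimethoxybenzyl)cyclobutan-1-one | O=C1CC(Cc2ccc(OC)c(OC)c2)C1(Cl)Cl | intermediate
5 | 3-(3,4-dimethoxybenzyl)cyclobutan-1-one (achiral, prochiral) | O=C1CC(Cc2ccc(OC)c(OC)c2)C1 | intermediate
6 | Criegee adduct, 3-(3,4-dimethoxybenzyl)-1-hydroperoxycyclobutan-1-ol (cis/trans, both achiral) | OOC1(O)CC(Cc2ccc(OC)c(OC)c2)C1 | intermediate (not isolated)
7 | (R)-4-(3,4-dimethoxybenzyl)dihydrofuran-2(3H)-one | O=C1C[C@@H](Cc2ccc(OC)c(OC)c2)CO1 | intermediate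
8 | vanillin acetate (4-formyl-2-methoxyphenyl acetate) | CC(=O)Oc1ccc(C=O)cc1OC | starting material
9 | lithium (4R)-4-(3,4-dimethoxybenzyl)-4,5-dihydrofuran-2-olate (lithium enolate of 7) | [Li+].[O-]C1=C[C@@H](Cc2ccc(OC)c(OC)c2)CO1 | intermediate (not isolated)
10 | lithium (4-acetoxy-3-methoxyphenyl)[(4R)-4-(3,4-dimethoxybenzyl)-2-oxooxolan-3-yl]methanolate (diastereomer mixture at C3 and the carbinol carbon; only C4 defined) | [Li+].[O-]C(c1ccc(OC(C)=O)c(OC)c1)C1C(=O)OC[C@@H]1Cc1ccc(OC)c(OC)c1 | intermediate (not isolated)
11 | (4-acetoxy-3-methoxyphenyl)[(4R)-4-(3,4-dimethoxybenzyl)-2-oxooxolan-3-yl]methyl acetate (same diastereomer mixture) | CC(=O)OC(c1ccc(OC(C)=O)c(OC)c1)C1C(=O)OC[C@@H]1Cc1ccc(OC)c(OC)c1 | intermediate (not isolated)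
12 | 4-{(E)-[(4R)-4-(3,4-dimethoxybenzyl)-2-oxooxolan-3-ylidene]methyl}-2-methoxyphenyl acetate | CC(=O)Oc1ccc(/C=C2/C(=O)OC[C@@H]2Cc2ccc(OC)c(OC)c2)cc1OC | intermediate (not isolated)
13 | (3E,4R)-4-(3,4-dimethoxybenzyl)-3-(4-hydroxy-3-methoxybenzylidene)oxolan-2-one | COc1cc(/C=C2/C(=O)OC[C@@H]2Cc2ccc(OC)c(OC)c2)ccc1O | target

**Totals**
Total step count: 4. Longest linear sequence: 4 (1 → 4 → 5 → 7 → 13).

**Steps most likely to fail**

Step 3 (the proposed new catalysis). The lactone will form, but the enantiomeric excess may be insufficient. Material of moderate ee can be tried for upgrade by recrystallising 13. The fallback uses known chemistry, sets out from 5 and returns at 7. Enantioselective deprotonation of 5 with a C2-symmetric chiral lithium amide, lithium bis[(S)-1-phenylethyl]amide or its mirror image (whichever gives the R series), in THF at −100 °C with TMSCl present as internal quench, gives the silyl enol ether (R)-{[3-(3,4-dimethoxybenzyl)cyclobut-1-en-1-yl]oxy}trimethylsilane F1. Ozonolysis of the enol C=C (O3, CH2Cl2–MeOH, −78 °C, stopped at the first excess of ozone to spare the arene) with NaBH4 work-up gives (R)-4-(3,4-dimethoxyphenyl)-3-(hydroxymethyl)butanoic acid F2, which closes to 7 on acidification with 1 M HCl.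

Step 4 (four events in one flask). Possible failures are retro-aldol on warming, incomplete elimination or an E/Z mixture; acetyl scrambling between phenol and aldolate is harmless. The fallback replaces the aldol/E1cB logic by phosphonate olefination, sets out from 7 and returns at 12. Treatment of 7 with lithium diisopropylamide LiN(CHMe2)2 (2.2 equiv) and diethyl chlorophosphate (THF, −78 → 0 °C; O-phosphorylation followed by 1,3 O→C phosphoryl shift) gives diethyl [(4S)-4-(3,4-dimethoxybenzyl)-2-oxooxolan-3-yl]phosphonate F3 (same spatial arrangement as 7; the descriptor changes only because P outranks O). Horner–Wadsworth–Emmons reaction of F3 with 8 (LiCl, DBU, MeCN, 20 °C) gives 12, which is de-acetylated with pyrrolidine as in step 4.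

Step 1. The electron-rich arene can be acylated and dichloroketene can polymerise, lowering the yield. The fallback changes the ketene equivalent, sets out from 1 and returns at 5, so step 2 is then not needed. N,N-Dimethylacetamide, Tf2O and 2,4,6-collidine in 1,2-dichloroethane generate N,N-dimethylketeniminium triflate F4, which adds [2+2] to 1 at reflux to give 3-(3,4-dimethoxybenzyl)-N,N-dimethylcyclobutan-1-iminium triflate F5. Hydrolysis with aqueous NaHCO3 gives 5.

**Further compounds**
F1 | step 3 | (R)-{[3-(3,4-dimethoxybenzyl)cyclobut-1-en-1-yl]oxy}trimethylsilane | C[Si](C)(C)OC1=C[C@H](Cc2ccc(OC)c(OC)c2)C1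
F2 | step 3 | (R)-4-(3,4-dimethoxyphenyl)-3-(hydroxymethyl)butanoic acid | OC(=O)C[C@@H](Cc1ccc(OC)c(OC)c1)CO
F3 | step 4 | diethyl [(4S)-4-(3,4-dimethoxybenzyl)-2-oxooxolan-3-yl]phosphonate (mixture of C3 epimers) | CCOP(=O)(OCC)C1C(=O)OC[C@@H]1Cc1ccc(OC)c(OC)c1
F4 | step 1 | N,N-dimethylketeniminium triflate | C=C=[N+](C)C.[O-]S(=O)(=O)C(F)(F)F
F5 | step 1 | 3-(3,4-dimethoxybenzyl)-N,N-dimethylcyclobutan-1-iminium triflate | C[N+](C)=C1CC(Cc2ccc(OC)c(OC)c2)C1.[O-]S(=O)(=O)C(F)(F)F
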